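The readings were generated by integration with constants of no real substance; the scatter is artificial.

The question was how much of the electrophile had reacted at the stated time in this flask, and how much of its unused nucleophile was still free.

| flask | electrophile | nucleophile | free base | remark | time |
|---|---|---|---|---|---|
| spring | 1 M | 0.74 M | 2 M | run made earlier |  |
| noon | 1 M | 1.7 M | 2 M | run made earlier |  |
| flask | 1.0 M | 1.10 M | 2.00 M |  | 6.0 h |

| run | time / h | electrophile / % | target / % |
|---|---|---|---|
| spring | 0.250 | 61 | 26 |
| spring | 0.667 | 48 | 38 |
| spring | 1.33 | 30 | 35 |
| spring | 2.00 | 27 | 34 |
| spring | 3.00 | 23 | 33 |
| spring | 4.00 | 13 | 28 |
| noon | 0.250 | 39 | 57 |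
| noon | 0.500 | 25 | 66 |
| noon | 0.833 | 15 | 70 |
| noon | 1.33 | 11 | 72 |
| noon | 2.00 | 4 | 72 |
| noon | 4.00 | 2 | 75 |

(scatter of a reading: 2 percentage points)

- part of the electrophile that has reacted at 6.0 h
- share of the unused nucleophile that is free and not bound as protonated nucleophile, at 6.0 h

- percentages count the electrophile that a species holds: one side product counts as two
- acid set free is meant together with its idle adduct
- the analysis behind the earlier runs scatters by 2 percentage points, standard deviation
- reactions considered so far: electrophile + nucleophile -> acid set free + target; electrophile + target -> side product; acid set free + free base <-> salt of the base; electrophile + acid set free <-> idle adduct; nucleophile + acid set free <-> protonated nucleophile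
- what has gone from electrophile into another species counts as reacted, even if it can come back
- the earlier runs do not show how much of nucleophile is bound; that part of a forecast is a guess

I began by dividing the rate at which nucleophile goes by the rate at which target appears, so that time dropped out. One nucleophile becomes target, and the acid set free can take a second as protonated nucleophile, so I reckoned the ratio as two. That gave the spring run a ration of 37.0% of its electrophile, and its target peaked at a reading of 38%.

For this flask, the ration, meaning the part of the charged electrophile that the nucleophile can serve at two per target, was 55.0%. This made nucleophile the limiting reagent and left 45.0% of the electrophile to go slowly. The spring electrophile readings fell late at 0.313 h⁻¹. Applied roughly over the full time, that left 6.87%, so I committed to 93.1% reacted.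

The weak link was the free share, which two per target reckoned as near zero in this flask. I reforged it from the scatter: two standard deviations on the spring target reading, doubled for nucleophile and set against the unused half of the spring charge, gave a rough limit of 21.6% free.

The forecast gave 96% reacted and 55% free, saying “The free share is a guess”; my limit stood lower.

The flask gave 94.1% reacted and a free share of 3.23%.

    electrophile + nucleophile → acid set free + target (k = 3.90 M⁻¹ h⁻¹)
    electrophile + target → side product (k = 0.440 M⁻¹ h⁻¹)
    acid set free + free base ⇌ salt of the base, settled at all times (K = 0.970 M⁻¹)
    electrophile + acid set free ⇌ idle adduct, settled at all times (K = 46.0 M⁻¹)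
    nucleophile + acid set free ⇌ protonated nucleophile, settled at all times (K = 820 M⁻¹)

At 3.00 h this flask held target at 48.1% of the electrophile charged, under the ration, with 2.23% of its nucleophile charge free. A neighbour flask with 0.40 M of electrophile has a ration of 138%, above its electrophile charge. Two nucleophile per electrophile then reckon 42.9% of its unused nucleophile as free, and that neighbour gave 46.8%.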